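(The numbers of this flask come from no measurement; no experiment stands behind them.)

Which single change to the next run keeps the most substrate out of the dormant form, and so leaves the most target?

substrate 1.0 M; reagent in the second phase 3.00 M; time 50 s; volume of the second phase over the first 1.0

- the target and crystals together standing at 50 s, as a percentage of the substrate charged
- concentration of target in solution at 12 s, in percent of saturation
- the change that raises the amount of target and crystals together at 50 s, in percent of the substrate charged most ("none" if none brings more than 2 percentage points) (west / north / south-west / north-east / none)
- amount of target and crystals together at 50 s, in percent of the substrate charged, after north

- west: doubling the solubility in step 4, all else as stated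
- north: doubling the transfer coefficient of step 3, all else as stated
- south-west: doubling the amount of reagent in the second phase, all else as stated
- north-east: doubling the dissolution coefficient of step 4, all else as stated

- target is meant together with its crystals
- in the second phase: reagent in the second phase; everything else is in the first
- charges count per volume of the first phase; a concentration in a rate is the amount of a species over the volume of its own phase; every rate counts per litre of the first phase
- solid, in amounts per volume of the solution: crystals
- run time (flask): 50 s

    substrate ⇌ dormant form (K1 = 2.9, k1 = 0.033 /s)
    target → over-reaction product (k2 = 2.3 × 10⁻⁴ /s)
    reagent in the reaction phase ⇌ reagent in the second phase, rate k3*([reagent in the reaction phase] - [reagent in the second phase]/K3) per volume of the first phase (K3 = 1.6, k3 = 0.16 /s)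
    crystals ⇌ target, rate k4*(cs4 - [target]) while solid is left; crystals form when [target] > cs4 (cs4 = 0.81 M, k4 = 1.8 /s)
    substrate + reagent in the reaction phase → target (k5 = 0.19 /M/s)

Substrate leaves by two ways: coupling with reagent in the reaction phase, at 0.19 /M/s times its concentration B, or passage to the dormant form, at 0.033 /s. My own reckoning counts what enters the dormant form as lost. It takes φ, the forward constant to the dormant form over the sum of that constant and the coupling constant times B, as the diverted share (the selectivity of this branch). But B depends on φ, since the reagent spent on coupling leaves the partition, so the answer goes back in:

first round, nothing spent: B = 1.15 M, φ = 13.1 %

second round: B = 0.820 M, φ = 17.5 %

third round: B = 0.836 M, φ = 17.2 %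

So about 82.8 % should become target. Partition balance is approached with a half-time of 2.67 s, shorter than the 21 s of substrate by its forward step to the dormant form, but the half-life of reagent in the reaction phase by coupling alone, with substrate as charged, is 3.6 s, so the balance is a first picture and no more.

With the reagent doubled, B = 1.99 M and φ = 8.03 %, a reckoned gain of 9.2 percentage points. The transfer coefficient, the solubility and the dissolution coefficient do not appear in φ. This reckoning therefore chooses to double the reagent in the next run.

The forecast gives 82.5 %, 77 % of saturation at 12 s, south-west as the best change, and 86 % after north: “Doubling the reagent speeds coupling most and so diverts the least substrate to the dormant form”.

The flask gives 82.2 %, 76.0 % of saturation, south-west as the best change and 85.0 % after north. South-west gains 7.1 points and north 2.8 points. The dormant form stands at 20.0 % after 25.0 s and 16.1 % after 50.0 s. Put back into φ, the reading of 0.618 M for reagent in the reaction phase after 5.00 s gives an early share of 21.9 %.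

The same flask stopped at 12 s, with 19 % of its substrate left, should by that early share hold 63.3 % as target and crystals. The computed value for that flask is 61.5 %.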